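**Plan**

- The target is a (2R,3S)-trans-flavanone (rings A, B, C) whose C3 carries ring D, the 4'-hydroxyphenyl ring of a 5,7-dihydroxyflavone. The last disconnections are one silyl ether and five benzyl ether C–O bonds.
- Ring C is then cut at C2–C3. C2 is benzylic and bound to O1, and C3 is alpha to the C4 ketone and bound to ring D. C3 therefore becomes the carbene carbon of an alpha-aryl alpha-diazoketone, and C2 the CH2 of a 4-(benzyloxy)benzyl ether on a ring A oxygen.
- The diazoketone goes back to a deoxybenzoin, cut at the CH2–ring D bond into a tri-etherified phloroacetophenone and a 3'-bromo-4'-hydroxyflavone. The flavone pyranone is cut at O1–C2 and C2–C3 into an acetophenone and an aldehyde, and one commercial acetophenone serves both halves.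
- Forward: the flavone pyranone ring arises first (chalcone, oxidative cyclisation), the halves are joined by enolate arylation, the diazo group is installed, ring C closes in the key step, and the phenols are freed.
- Stereochemistry: C2 comes from the chiral dirhodium carboxylate, which picks one enantiotopic benzylic hydrogen. C3 comes from base equilibration to the trans isomer.

Key step: step 8

Assumption: Rh2(S-PTTL)4 is taken to select the benzylic hydrogen that leads to the 2R series; should the sense prove opposite, the mirror-image catalyst Rh2(R-PTTL)4 would be used in the same step with nothing else changed.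

**Route**

Step 1
Reactants: 1 1-[2,4-bis(benzyloxy)-6-hydroxyphenyl]ethanone; 2 4-(benzyloxy)benzyl chloride
Product: 3 1-{2,4-bis(benzyloxy)-6-[4-(benzyloxy)benzyloxy]phenyl}ethanone
Conditions: K2CO3, Bu4NI (cat.), DMF, 70 °C
Reagents that add atoms: none
Why: Williamson ether synthesis in which the phenoxide of the one free, chelated ortho hydroxyl displaces chloride from the benzylic halide by SN2, with iodide catalysis and warm DMF overcoming the hydrogen bond to the ketone and carbonate too weak a base to deprotonate the acetyl methyl group.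

Step 2
Reactants: 4 3-bromo-4-hydroxybenzaldehyde
Product: 5 3-bromo-4-(methoxymethoxy)benzaldehyde
Conditions: MOMCl, K2CO3, acetone, 0 °C to rt
Reagents that add atoms: chloromethyl methyl ether (MOMCl), COCCl
Why: Williamson-type O-alkylation with the reactive chloromethyl ether masks the acidic phenol as a methoxymethyl (MOM) acetal, so that the aldehyde is not deactivated as its phenoxide in the aldol condensation that follows.

Step 3
Reactants: 5 3-bromo-4-(methoxymethoxy)benzaldehyde; 1 1-[2,4-bis(benzyloxy)-6-hydroxyphenyl]ethanone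
Product: 6 (E)-1-[2,4-bis(benzyloxy)-6-hydroxyphenyl]-3-[3-bromo-4-(methoxymethoxy)phenyl]prop-2-en-1-one
Conditions: KOH (aq.), EtOH/THF, rt
Reagents that add atoms: none
Why: Claisen–Schmidt condensation in which the acetophenone enolate adds to the non-enolisable aldehyde and E1cB loss of water gives the conjugated E-enone, which with a 6'-alkoxy group stays in the open chalcone form.

Step 4
Reactants: 6 (E)-1-[2,4-bis(benzyloxy)-6-hydroxyphenyl]-3-[3-bromo-4-(methoxymethoxy)phenyl]prop-2-en-1-one
Product: 8 5,7-bis(benzyloxy)-2-(3-bromo-4-hydroxyphenyl)-4H-chromen-4-one, via MOM-protected bromoflavone 7 (not isolated)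
Conditions: iodine (I2, cat.), DMSO, 130 °C; then HCl (aq.), MeOH, 60 °C
Reagents that add atoms: none
Why: Iodine/DMSO oxidative cyclisation of a 2'-hydroxychalcone (oxa-Michael closure, alpha-iodination and loss of HI, with DMSO reoxidising iodide) builds the pyranone ring, and the acid finish cleaves the MOM acetal while the benzyl ethers and the aryl bromide stay untouched.

Step 5
Reactants: 3 1-{2,4-bis(benzyloxy)-6-[4-(benzyloxy)benzyloxy]phenyl}ethanone; 8 5,7-bis(benzyloxy)-2-(3-bromo-4-hydroxyphenyl)-4H-chromen-4-one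
Product: 9 1-{2,4-bis(benzyloxy)-6-[4-(benzyloxy)benzyloxy]phenyl}-2-{5-[5,7-bis(benzyloxy)-4-oxo-4H-chromen-2-yl]-2-hydroxyphenyl}ethanone
Conditions: Pd2(dba)3 (zerovalent palladium, cat.), 1,2-bis(di-tert-butylphosphinomethyl)benzene, NaOtBu, toluene/THF, 80 °C; NH4Cl (aq.) work-up
Reagents that add atoms: none
Why: Palladium-catalysed alpha-arylation of a ketone enolate (Buchwald–Hartwig type), a coupling known to accept unprotected ortho-bromophenols as their phenoxides, forms the CH2–ring D bond by oxidative addition into C–Br, enolate binding and reductive elimination, with the bulky bisphosphine and the ortho substituent holding it at monoarylation and the neutral work-up avoiding acid-promoted closure to a benzofuran.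

Step 6
Reactants: 9 1-{2,4-bis(benzyloxy)-6-[4-(benzyloxy)benzyloxy]phenyl}-2-{5-[5,7-bis(benzyloxy)-4-oxo-4H-chromen-2-yl]-2-hydroxyphenyl}ethanone
Product: 10 1-{2,4-bis(benzyloxy)-6-[4-(benzyloxy)benzyloxy]phenyl}-2-{5-[5,7-bis(benzyloxy)-4-oxo-4H-chromen-2-yl]-2-[(tert-butyldiphenylsilyl)oxy]phenyl}ethanone
Conditions: TBDPSCl, imidazole, DMF, rt
Reagents that add atoms: tert-butyl(chloro)diphenylsilane (TBDPSCl), CC(C)(C)[Si](Cl)(c1ccccc1)c1ccccc1
Why: Imidazole-promoted silylation of the only free phenol gives a tert-butyldiphenylsilyl (TBDPS) ether, a ring D oxygen substituent that has neither an alpha C–H bond nor a carbonyl group to intercept the later carbene.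

Step 7
Reactants: 10 1-{2,4-bis(benzyloxy)-6-[4-(benzyloxy)benzyloxy]phenyl}-2-{5-[5,7-bis(benzyloxy)-4-oxo-4H-chromen-2-yl]-2-[(tert-butyldiphenylsilyl)oxy]phenyl}ethanone
Product: 11 1-{2,4-bis(benzyloxy)-6-[4-(benzyloxy)benzyloxy]phenyl}-2-{5-[5,7-bis(benzyloxy)-4-oxo-4H-chromen-2-yl]-2-[(tert-butyldiphenylsilyl)oxy]phenyl}-2-diazoethanone
Conditions: p-ABSA, DBU, MeCN, 0 °C to rt
Reagents that add atoms: 4-acetamidobenzenesulfonyl azide (p-ABSA), CC(=O)Nc1ccc(cc1)S(=O)(=O)N=[N+]=[N-]
Why: Regitz diazo transfer in which DBU deprotonates the methylene activated by both the ketone and ring D, the enolate attacks the terminal nitrogen of the sulfonyl azide, and the triazene collapses to the alpha-aryl alpha-diazoketone and the sulfonamide.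

Step 8
Reactants: 11 1-{2,4-bis(benzyloxy)-6-[4-(benzyloxy)benzyloxy]phenyl}-2-{5-[5,7-bis(benzyloxy)-4-oxo-4H-chromen-2-yl]-2-[(tert-butyldiphenylsilyl)oxy]phenyl}-2-diazoethanone
Product: 13 (2R,3S)-5,7-bis(benzyloxy)-2-[4-(benzyloxy)phenyl]-3-{5-[5,7-bis(benzyloxy)-4-oxo-4H-chromen-2-yl]-2-[(tert-butyldiphenylsilyl)oxy]phenyl}chroman-4-one, via cis-flavanone 12 (not isolated)
Conditions: Rh2(S-PTTL)4 (dirhodium tetrakis[N-phthaloyl-(S)-tert-leucinate], 2 mol %), toluene, −20 °C to rt, slow addition of 11; then DBU (0.1 equiv), 0 °C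
Reagents that add atoms: none
Why: Rh2(S-PTTL)4 takes up the diazo carbon of 11, N2 leaves, and the divalent-rhodium-bound donor/acceptor carbene at C3 (donor ring D, acceptor the aroyl ketone) inserts through a concerted three-centre transition state with hydride-transfer character into a benzylic C–H bond of the ortho 4-(benzyloxy)benzyl ether, which forms C2–C3 and frees the catalyst. The closest known reaction type is the chiral dirhodium carboxylate catalysed C–H insertion of ortho-alkoxyaryl diazoketones to chroman-4-ones, together with insertions of aryl-substituted carbenes into benzylic ether C–H bonds. Ring C closes as a six-membered ring by 1,6-insertion (carbene carbon, C4, C4a, C8a, O1, benzylic carbon), and no five-membered ring can arise by insertion because the 1,5 position is O1. C2 is set by the chiral pocket of the four N-phthaloyl-tert-leucinate ligands, which select one of the two enantiotopic benzylic hydrogens, and C3 is set afterwards under thermodynamic control, since DBU equilibrates the kinetically formed cis isomer 12 through its enol form to the diequatorial trans isomer 13 while C2 stays untouched. The step needs insertion to win over attack of O1 on the carbene (oxonium ylide, then 1,2-benzyl shift) and over reaction at ring D: O1 is a weakly basic aryl ether oxygen, the donor/acceptor carbene is discriminating and the bulky carboxylate walls disfavour the ylide, while the ring D oxygen carries a silyl group without an alpha C–H bond or a carbonyl. It also needs the 4-(benzyloxy)benzyl CH2 to react ahead of the CH2 of the plain benzyl ether on the other ortho oxygen, which lies at the same 1,6 distance: the para-alkoxy group stabilises the positive charge that builds up on carbon in the transition state, so the electrophilic carbene should favour that site and the low temperature should sharpen the preference, the minor 2-phenyl regioisomer would be removed by chromatography, and the benzyl CH2 groups at C7 and on the flavone are out of reach.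

Step 9
Reactants: 13 (2R,3S)-5,7-bis(benzyloxy)-2-[4-(benzyloxy)phenyl]-3-{5-[5,7-bis(benzyloxy)-4-oxo-4H-chromen-2-yl]-2-[(tert-butyldiphenylsilyl)oxy]phenyl}chroman-4-one
Product: 14 (2R,3S)-5,7-bis(benzyloxy)-2-[4-(benzyloxy)phenyl]-3-{5-[5,7-bis(benzyloxy)-4-oxo-4H-chromen-2-yl]-2-hydroxyphenyl}chroman-4-one
Conditions: HF·pyridine, pyridine, THF, 0 °C
Reagents that add atoms: none
Why: Fluoride-driven cleavage of the aryl silyl ether (strong Si–F bond) under buffered, weakly acidic conditions should form no enolate, so neither C3 epimerisation nor retro-oxa-Michael opening at C2 is expected, and the benzyl ethers are inert.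

Step 10
Reactants: 14 (2R,3S)-5,7-bis(benzyloxy)-2-[4-(benzyloxy)phenyl]-3-{5-[5,7-bis(benzyloxy)-4-oxo-4H-chromen-2-yl]-2-hydroxyphenyl}chroman-4-one
Product: 15 (2R,3S)-5,7-dihydroxy-3-[5-(5,7-dihydroxy-4-oxo-4H-chromen-2-yl)-2-hydroxyphenyl]-2-(4-hydroxyphenyl)chroman-4-one
Conditions: H2 (1 atm), Pd/C (palladium on carbon, 10 wt %), EtOAc/THF, rt
Reagents that add atoms: none
Why: Catalytic hydrogenolysis of the five benzylic C–O ether bonds under neutral conditions leaves both stereocentres untouched, and because the flavone C2–C3 double bond, the ketones and the cyclic benzylic C2–O1 bond react more slowly, the reaction is stopped once the calculated amount of H2 is taken up.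

**Compound list**

1 | 1-[2,4-bis(benzyloxy)-6-hydroxyphenyl]ethanone (2',4'-bis(benzyloxy)-6'-hydroxyacetophenone) | CC(=O)c1c(O)cc(OCc2ccccc2)cc1OCc1ccccc1 | starting material
2 | 4-(benzyloxy)benzyl chloride | ClCc1ccc(OCc2ccccc2)cc1 | starting material
3 | 1-{2,4-bis(benzyloxy)-6-[4-(benzyloxy)benzyloxy]phenyl}ethanone | CC(=O)c1c(OCc2ccc(OCc3ccccc3)cc2)cc(OCc2ccccc2)cc1OCc1ccccc1 | intermediate
4 | 3-bromo-4-hydroxybenzaldehyde | O=Cc1ccc(O)c(Br)c1 | starting material
5 | 3-bromo-4-(methoxymethoxy)benzaldehyde | O=Cc1ccc(OCOC)c(Br)c1 | intermediate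
6 | (E)-1-[2,4-bis(benzyloxy)-6-hydroxyphenyl]-3-[3-bromo-4-(methoxymethoxy)phenyl]prop-2-en-1-one | O=C(/C=C/c1ccc(OCOC)c(Br)c1)c1c(O)cc(OCc2ccccc2)cc1OCc1ccccc1 | intermediate
7 | 5,7-bis(benzyloxy)-2-[3-bromo-4-(methoxymethoxy)phenyl]-4H-chromen-4-one (formed in the flask in step 4) | O=c1cc(-c2ccc(OCOC)c(Br)c2)oc2cc(OCc3ccccc3)cc(OCc3ccccc3)c12 | intermediate
8 | 5,7-bis(benzyloxy)-2-(3-bromo-4-hydroxyphenyl)-4H-chromen-4-one | O=c1cc(-c2ccc(O)c(Br)c2)oc2cc(OCc3ccccc3)cc(OCc3ccccc3)c12 | intermediate
9 | 1-{2,4-bis(benzyloxy)-6-[4-(benzyloxy)benzyloxy]phenyl}-2-{5-[5,7-bis(benzyloxy)-4-oxo-4H-chromen-2-yl]-2-hydroxyphenyl}ethanone | O=C(Cc1cc(-c2cc(=O)c3c(OCc4ccccc4)cc(OCc4ccccc4)cc3o2)ccc1O)c1c(OCc2ccc(OCc3ccccc3)cc2)cc(OCc2ccccc2)cc1OCc1ccccc1 | intermediate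
10 | 1-{2,4-bis(benzyloxy)-6-[4-(benzyloxy)benzyloxy]phenyl}-2-{5-[5,7-bis(benzyloxy)-4-oxo-4H-chromen-2-yl]-2-[(tert-butyldiphenylsilyl)oxy]phenyl}ethanone | O=C(Cc1cc(-c2cc(=O)c3c(OCc4ccccc4)cc(OCc4ccccc4)cc3o2)ccc1O[Si](c1ccccc1)(c1ccccc1)C(C)(C)C)c1c(OCc2ccc(OCc3ccccc3)cc2)cc(OCc2ccccc2)cc1OCc1ccccc1 | intermediate
11 | 1-{2,4-bis(benzyloxy)-6-[4-(benzyloxy)benzyloxy]phenyl}-2-{5-[5,7-bis(benzyloxy)-4-oxo-4H-chromen-2-yl]-2-[(tert-butyldiphenylsilyl)oxy]phenyl}-2-diazoethanone | O=C(C(=[N+]=[N-])c1cc(-c2cc(=O)c3c(OCc4ccccc4)cc(OCc4ccccc4)cc3o2)ccc1O[Si](c1ccccc1)(c1ccccc1)C(C)(C)C)c1c(OCc2ccc(OCc3ccccc3)cc2)cc(OCc2ccccc2)cc1OCc1ccccc1 | intermediate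
12 | (2R,3R)-5,7-bis(benzyloxy)-2-[4-(benzyloxy)phenyl]-3-{5-[5,7-bis(benzyloxy)-4-oxo-4H-chromen-2-yl]-2-[(tert-butyldiphenylsilyl)oxy]phenyl}chroman-4-one (cis; formed in the flask in step 8) | O=C1c2c(OCc3ccccc3)cc(OCc3ccccc3)cc2O[C@@H](c2ccc(OCc3ccccc3)cc2)[C@H]1c1cc(-c2cc(=O)c3c(OCc4ccccc4)cc(OCc4ccccc4)cc3o2)ccc1O[Si](c1ccccc1)(c1ccccc1)C(C)(C)C | intermediate
13 | (2R,3S)-5,7-bis(benzyloxy)-2-[4-(benzyloxy)phenyl]-3-{5-[5,7-bis(benzyloxy)-4-oxo-4H-chromen-2-yl]-2-[(tert-butyldiphenylsilyl)oxy]phenyl}chroman-4-one (trans) | O=C1c2c(OCc3ccccc3)cc(OCc3ccccc3)cc2O[C@@H](c2ccc(OCc3ccccc3)cc2)[C@@H]1c1cc(-c2cc(=O)c3c(OCc4ccccc4)cc(OCc4ccccc4)cc3o2)ccc1O[Si](c1ccccc1)(c1ccccc1)C(C)(C)C | intermediate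
14 | (2R,3S)-5,7-bis(benzyloxy)-2-[4-(benzyloxy)phenyl]-3-{5-[5,7-bis(benzyloxy)-4-oxo-4H-chromen-2-yl]-2-hydroxyphenyl}chroman-4-one | O=C1c2c(OCc3ccccc3)cc(OCc3ccccc3)cc2O[C@@H](c2ccc(OCc3ccccc3)cc2)[C@@H]1c1cc(-c2cc(=O)c3c(OCc4ccccc4)cc(OCc4ccccc4)cc3o2)ccc1O | intermediate
15 | (2R,3S)-5,7-dihydroxy-3-[5-(5,7-dihydroxy-4-oxo-4H-chromen-2-yl)-2-hydroxyphenyl]-2-(4-hydroxyphenyl)chroman-4-one (CNP0324936.1) | O=C1c2c(O)cc(O)cc2O[C@@H](c2ccc(O)cc2)[C@@H]1c1cc(-c2cc(=O)c3c(O)cc(O)cc3o2)ccc1O | target

**Step count**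

Total: 10 steps. Longest linear sequence: 9 steps (steps 2 to 10, from 3-bromo-4-hydroxybenzaldehyde 4); the ring A branch (step 1) joins at step 5.

**Steps most likely to fail, with fallbacks**

Step 8. Four things may go wrong here. The ring A ether oxygen may attack the carbene and the benzylic group may then migrate from oxygen to carbon. Insertion may leak to the plain benzyl ether on the other ortho oxygen. The catalyst may discriminate poorly between the two benzylic hydrogens. The base equilibration may open ring C by retro-oxa-Michael reaction and erode C2. The fallback sets out from 10 and uses condensation chemistry with resolution, which also fixes the regiochemistry because ring C then closes through the one free ring A oxygen. Trifluoroacetic acid in CH2Cl2 at 0 °C with pentamethylbenzene as cation scavenger should remove the acid-labile 4-(benzyloxy)benzyl ether alone and give 1-[2,4-bis(benzyloxy)-6-hydroxyphenyl]-2-{5-[5,7-bis(benzyloxy)-4-oxo-4H-chromen-2-yl]-2-[(tert-butyldiphenylsilyl)oxy]phenyl}ethanone F1. Knoevenagel condensation of F1 with commercial 4-(benzyloxy)benzaldehyde (O=Cc1ccc(OCc2ccccc2)cc1; piperidinium acetate, toluene, 80 °C) followed by 6-endo oxa-Michael closure should give the trans-2,3-diaryl chromanone as the racemate, that is 13 together with its (2S,3R)-enantiomer F2. Preparative HPLC on a chiral stationary phase then separates the two, and the route is rejoined at 13.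

Step 5. The catalyst may stall on the sodium phenoxide of 8, a second arylation may occur, or the alkoxide base may attack the pyranone ring. The fallback sets out from 8 and 3 and forms the same bond without strong base. Silylation of 8 (TBDPSCl, imidazole, DMF) should give 5,7-bis(benzyloxy)-2-{3-bromo-4-[(tert-butyldiphenylsilyl)oxy]phenyl}-4H-chromen-4-one F3. Enolisation of 3 (LiN(SiMe3)2, Me3SiCl, THF, −78 °C) should give the trimethylsilyl enol ether [(1-{2,4-bis(benzyloxy)-6-[4-(benzyloxy)benzyloxy]phenyl}vinyl)oxy]trimethylsilane F4. Palladium-catalysed arylation of the tin enolate generated in the flask from F4 and Bu3SnF (PdCl2[P(o-tol)3]2 as a divalent palladium precatalyst, toluene, 100 °C) with F3 should give the silylated deoxybenzoin directly. The route is rejoined at 10, and step 6 is no longer needed.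

Step 10. Hydrogen may reduce the flavone C2–C3 double bond or cleave the cyclic benzylic C2–O1 bond before all five ether bonds are gone. The fallback sets out from 14 and is non-reductive: BCl3 with pentamethylbenzene as a benzyl cation scavenger in CH2Cl2 at −78 °C should cleave all five aryl benzyl ethers and deliver 15 directly. No compound outside the list is made on this path (F0).

**Further compounds**

F1 | step 8 | 1-[2,4-bis(benzyloxy)-6-hydroxyphenyl]-2-{5-[5,7-bis(benzyloxy)-4-oxo-4H-chromen-2-yl]-2-[(tert-butyldiphenylsilyl)oxy]phenyl}ethanone | O=C(Cc1cc(-c2cc(=O)c3c(OCc4ccccc4)cc(OCc4ccccc4)cc3o2)ccc1O[Si](c1ccccc1)(c1ccccc1)C(C)(C)C)c1c(O)cc(OCc2ccccc2)cc1OCc1ccccc1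
F2 | step 8 | (2S,3R)-5,7-bis(benzyloxy)-2-[4-(benzyloxy)phenyl]-3-{5-[5,7-bis(benzyloxy)-4-oxo-4H-chromen-2-yl]-2-[(tert-butyldiphenylsilyl)oxy]phenyl}chroman-4-one (enantiomer of 13) | O=C1c2c(OCc3ccccc3)cc(OCc3ccccc3)cc2O[C@H](c2ccc(OCc3ccccc3)cc2)[C@H]1c1cc(-c2cc(=O)c3c(OCc4ccccc4)cc(OCc4ccccc4)cc3o2)ccc1O[Si](c1ccccc1)(c1ccccc1)C(C)(C)C
F3 | step 5 | 5,7-bis(benzyloxy)-2-{3-bromo-4-[(tert-butyldiphenylsilyl)oxy]phenyl}-4H-chromen-4-one | O=c1cc(-c2ccc(O[Si](c3ccccc3)(c3ccccc3)C(C)(C)C)c(Br)c2)oc2cc(OCc3ccccc3)cc(OCc3ccccc3)c12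
F4 | step 5 | [(1-{2,4-bis(benzyloxy)-6-[4-(benzyloxy)benzyloxy]phenyl}vinyl)oxy]trimethylsilane | C=C(O[Si](C)(C)C)c1c(OCc2ccc(OCc3ccccc3)cc2)cc(OCc2ccccc2)cc1OCc1ccccc1
F0 | step 10 | none | none
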